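Atoms carry cassane numbers throughout. α means below and β above the plane when the C10 methyl group is drawn β.

## Analysis of the target

1. Spirocaesalmin (28) is a rearranged cassane.
   - Rings A (C1–C5, C10) and B (C5–C10) form a trans-decalin.
   - Ring C is contracted to a cyclopentane (C8, C9, C11, C13, C14) that is trans-fused to ring B.
   - C13 is the spiro atom of a γ-lactone, ring D (C13, C12(=O), O, C16, C15), whose C15–C16 bond carries an epoxide oxygen.
2. There are ten stereocentres (C1, C5, C7, C8, C9, C10, C13, C14, C15, C16). The ring B substituents are all equatorial (7β-OAc, C8–C14, C9–C11; H8 β, H9 α), so they are thermodynamically favoured once C10 is fixed. In contrast, 1α-OAc and 5α-OH are syn-axial and sit between the quaternary carbons C4 and C10.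
3. At the spiro centre, C15 is β and cis to the 14β-CO2CH3 group, and C12 is α. The epoxide oxygen lies on the face of ring D that looks toward C14, which is the face shielded by this ester.
4. The sensitive groups are the acyloxy-epoxide (an acylal, comparable to a 1,2-anhydro sugar), two secondary acetates, a methyl ester with an epimerisable α-hydrogen (H14), and the tertiary alcohol.
5. Three things make the synthesis hard:
   - the all-carbon quaternary C13 next to C14 on a trans-hydrindane;
   - the epoxide on the hindered face, which rules out a simple final epoxidation of an enol lactone;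
   - the C5 carbinol between C4 and C10.
6. The route exploits one feature. Ring D is, atom for atom, tetronic acid: C12 is the lactone carbonyl, C13 the doubly C–H acidic carbon, C15 the oxygen-bearing carbon and C16 the OCH2 group. Both ring C bonds of C13 lead to carbons that can be made electrophilic: C11H2, and C14, which is α to the ester and β to the C7 oxygen.

## Retrosynthetic reasoning

**C5–O, 28 ⇒ 26.** The tertiary alcohol is removed last in the analysis, so it is installed last. In 26 the C5=C6 bond is the only alkene. A Markovnikov radical hydration therefore has no competitor, and no step of the route has to tolerate a β-hydroxy ketone. The forward reaction has to deliver oxygen to the α face of a C5 radical whose β face is closed by the C10 and 4β methyl groups.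

**Epoxide C16–O, C15–H and C7–H, 26 ⇒ 25 ⇒ 23 ⇒ 22.**
- The epoxide oxygen is taken to be the former ketone oxygen of a furan-2,4-dione.
- Cutting C16–O(epoxide) gives a trans-bromohydrin, and this comes from the 16-bromo ketone 23.
- The 14β ester blocks one face of ring D, so bromine and hydride both enter from the C11 side. The oxygen is then left on the C14 side, where the target has it.
- An epoxidation would do the opposite.
- The same hydride step reduces the C7 enone to the equatorial alcohol.

**C13–C14 and C13–C11, 22 ⇒ 19 + 20 (key disconnection).**
- Both ring C bonds of the spiro carbon are cut at once, which sets free ring D as tetronic acid (20).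
- What remains is the bicyclic 19, in which C14 is the β-carbon of an ene-keto-ester and C11 carries bromide.
- No other pair of cuts removes a whole ring, a quaternary centre and four skeletal carbons with their three oxygens in one stroke.
- The two arms at C8 and C9 are equatorial before closure, so the trans B/C fusion does not have to be made by the ring-forming step itself.
- The forward reaction must add C13 to C14, alkylate the same carbon at C11, and choose the face that puts C15 on the β side.

**C8=C14, 19 ⇒ 14 + 15.** The two-carbon unit C14–C17 is methyl glyoxylate (15). C8 is the only enolisable position of enone 14, because C6 is vinylic and C4 and C10 are quaternary. The aldol condensation therefore has a single site.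

**C7=O, C11–Br and C9–H, 14 ⇒ 13 ⇒ 11 ⇒ 10 ⇒ 9.**
- C7 is the only allylic CH2 of 13.
- The C11 bromide comes from the primary alcohol of 11.
- H9 is delivered to the α face of the C8=C9 bond of 10, under the direction of the 1α-hydroxyl group.
- Diol 10 is the reduced form of lactone 9. The tether carbon of the cycloaddition is thus kept as C11 and brought to the CH2 level before any other ester is present.

**C9–C10 and C7–C8, 9 ⇒ 8 ⇒ 6 + 7.** Ring B is opened by a retro-Diels–Alder cut. The propiolate tether on the 1α-oxygen of 8 forces the alkyne onto the α face of the ring A diene. The single stereocentre of 6 (C1) thereby controls the quaternary C10. An alkyne is chosen so that no C8/C9 stereochemistry has to be controlled in a strained lactone.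

**Ring A, 6 ⇒ 5 ⇒ 3 ⇒ 2 ⇒ 1.** The dienol is traced back through an enantioselective ketone reduction and a carbonyl transposition to the commercial dione 1. This dione already holds the gem-dimethyl carbon C4.

## Alternatives that were turned down

**Alternative 1:** the textbook cut.
- *Disconnection:* the lactone C–O bond and the C13–C15 bond are cut. The precursor is the allyl diester A1.
- *Forward key step:* allylation of a ring C ester enolate. Ozonolysis, enol lactonisation and epoxidation would follow.
- *Reasons for rejection:*
  - The electrophile would enter anti to the 14β ester, on the α face, which is the wrong face for C15.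
  - The amide base is not compatible with two acetates.
  - Ring C still has to be built beforehand.
  - The final epoxidation would come from the open C11 side and give the wrong epoxide face.
  - At least four operations are spent on ring D alone.

**Alternative 2:** the biomimetic cut.
- *Disconnection:* C11–C13 is cut and C11 is reconnected to C12, which leads to the cassane furan A2.
- *Forward key step:* oxidation of the furan with a 1,2-shift of C11 from C12 to C13, contracting ring C.
- *Reasons for rejection:*
  - The shift needs cationic character at C13, next to an acetal carbon. Electrophilic oxidants, however, attack a 2,3-dialkylfuran at C16 or C12.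
  - The primary products open to the cis-enedione.
  - H16 migrates or is abstracted more easily than C11 shifts, which makes C16 and not C12 the carbonyl.
  - The acidic H14 invites elimination toward C13=C14.
  - A2 is no simpler than the target in rings A and B.
  - Its furan would have to survive allylic oxidation and radical hydration.

**Alternative 3:** the 1,4-dicarbonyl cut.
- *Disconnection:* C13–C14 is cut, the central bond between the C12 and C17 carbonyl groups. The precursor is the ester butenolide A3.
- *Forward key step:* intramolecular oxidative coupling of the ester enolate with the butenolide dienolate.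
- *Reasons for rejection:*
  - Double deprotonation with amide bases cannot be done next to two acetates and a tertiary alcohol, so protecting group exchanges are needed.
  - The butenolide has to be brought in by a separate multi-step sequence at C11.
  - Its conjugated alkene competes in the radical hydration of C5=C6.
  - The product is again an enol lactone, whose direct epoxidation attacks the wrong face.

Key step: step 13

Assumption (remark on the chemistry): the exocyclic double bond of 19 is drawn as the Z isomer (ester syn to the C7 carbonyl). This is the isomer free of allylic strain with the C9 side chain. The E isomer would react in step 13 in the same way.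

## Route

Step 1
Reactants: 1 4,4-dimethylcyclohexane-1,3-dione
Product: 2 2,4,4-trimethylcyclohexane-1,3-dione
Conditions: MeI, K2CO3, acetone, reflux
Reagents that add atoms: iodomethane CI
Why: C-alkylation of a 1,3-dione enolate (SN2); the carbon between the two carbonyl groups is the softest nucleophilic site and becomes C10 with its methyl group.

Step 2
Reactants: 2 2,4,4-trimethylcyclohexane-1,3-dione
Product: 3 3-isobutoxy-2,6,6-trimethylcyclohex-2-en-1-one
Conditions: i-BuOH, TsOH (cat.), toluene, reflux, water separator
Reagents that add atoms: 2-methylpropan-1-ol CC(C)CO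
Why: Acid-catalysed vinylogous esterification; the alcohol attacks the carbonyl group remote from the gem-dimethyl carbon, so the ketone next to C(CH3)2 (the later C5) stays free.

Step 3
Reactants: 3 3-isobutoxy-2,6,6-trimethylcyclohex-2-en-1-one
Product: 5 2,4,4-trimethyl-3-vinylcyclohex-2-en-1-one, via tertiary carbinol 4 (not isolated)
Conditions: CH2=CHMgBr, CeCl3, THF, −78 to 0 °C; then 1 M HCl, rt
Reagents that add atoms: vinylmagnesium bromide C=C[Mg]Br
Why: Stork–Danheiser carbonyl transposition: 1,2-addition to the hindered ketone (the cerium salt suppresses enolisation), then acid-induced loss of isobutanol gives the cross-conjugated dienone that holds the diene C10=C5–C6=C7.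

Step 4
Reactants: 5 2,4,4-trimethyl-3-vinylcyclohex-2-en-1-one
Product: 6 (S)-2,4,4-trimethyl-3-vinylcyclohex-2-en-1-ol
Conditions: (R)-2-methyl-CBS-oxazaborolidine (10 mol %), BH3·SMe2, toluene, −40 °C; MeOH, then water
Reagents that add atoms: none
Why: Corey–Bakshi–Shibata reduction; the α-substituted alkenyl arm acts as the large group and the CH2 arm as the small group, so the (R)-catalyst should give the (S)-alcohol, which is C1 with its oxygen α.

Step 5
Reactants: 6 (S)-2,4,4-trimethyl-3-vinylcyclohex-2-en-1-ol; 7 propiolic acid
Product: 8 (S)-dienyl propiolate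
Conditions: DCC, DMAP (cat.), CH2Cl2, −20 to 0 °C
Reagents that add atoms: none
Why: Steglich esterification under mild conditions with retention at C1; the low temperature limits addition of the catalyst to the alkynoate.

Step 6
Reactants: 8 (S)-dienyl propiolate
Product: 9 tricyclic dienyl lactone
Conditions: toluene, BHT (cat.), 110–130 °C, sealed tube
Reagents that add atoms: none
Why: Type 1 intramolecular Diels–Alder reaction of an ester-tethered alkynoate closes ring B and the five-membered lactone (bonds C9–C10 and C7–C8). The three-atom tether on the 1α-oxygen allows attack only on the α face of the diene, so the C10 methyl group ends up β. The 1,4-diene cannot aromatise because C10 is quaternary.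

Step 7
Reactants: 9 tricyclic dienyl lactone
Product: 10 diene diol
Conditions: DIBAL-H (4.5 equiv), CH2Cl2, −78 to 0 °C; aqueous Rochelle salt
Reagents that add atoms: none
Why: 1,2-Reduction of an α,β-unsaturated lactone to the allylic diol; it brings the tether carbon C11 to the CH2 level while no other ester is present and frees the 1α-hydroxyl group.

Step 8
Reactants: 10 diene diol
Product: 11 ene diol
Conditions: H2 (1 atm), [Ir(cod)(PCy3)(py)]PF6 (5 mol %), CH2Cl2, rt
Reagents that add atoms: none
Why: Hydroxyl-directed homogeneous hydrogenation. The homoallylic 1α-OH binds the cationic iridium catalyst and the C10 methyl group closes the β face, so both hydrogens go to the α face of C8=C9 (9α-H, CH2OH equatorial). The C5=C6 bond next to the gem-dimethyl carbon is slower.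

Step 9
Reactants: 11 ene diol
Product: 13 bromo acetate, via bromo alcohol 12 (not isolated)
Conditions: CBr4, PPh3, CH2Cl2, 0 °C; then pyridine, Ac2O, DMAP (cat.), rt
Reagents that add atoms: tetrabromomethane BrC(Br)(Br)Br; acetic anhydride CC(=O)OC(C)=O
Why: Appel reaction, selective for the primary alcohol over the axial secondary 1α-OH, followed by acetylation of the latter in the same flask; no stereocentre is touched.

Step 10
Reactants: 13 bromo acetate
Product: 14 bromo enone
Conditions: Rh2(cap)4 (1 mol %), aq. t-BuOOH, 1,2-dichloroethane, 40 °C
Reagents that add atoms: tert-butyl hydroperoxide CC(C)(C)OO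
Why: Dirhodium caprolactamate catalysed allylic C–H oxidation, as used for the conversion of 5-ene steroids into 7-ketones; C7 is the only allylic CH2 because C4 and C10 are quaternary.

Step 11
Reactants: 14 bromo enone; 15 methyl glyoxylate
Product: 17 aldol adduct, via silyl dienol ether 16 (not isolated)
Conditions: TMSOTf, Et3N, CH2Cl2, 0 °C; pentane, filtration; then 15, Sc(OTf)3 (10 mol %), CH2Cl2, −40 °C; 1 M HCl
Reagents that add atoms: trimethylsilyl trifluoromethanesulfonate C[Si](C)(C)OS(=O)(=O)C(F)(F)F (silyl group in 16 only)
Why: Soft enolisation and Mukaiyama aldol addition. C8 is the only enolisable carbon, and the silyl dienol ether is too weak a nucleophile to displace the C11 bromide, so no cyclopropane should form. The new centres at C8 and C14 are erased in step 12.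

Step 12
Reactants: 17 aldol adduct
Product: 19 (Z)-ene-keto-ester, via aldol mesylate 18 (not isolated)
Conditions: MsCl, Et3N, CH2Cl2, 0 °C to rt
Reagents that add atoms: methanesulfonyl chloride CS(=O)(=O)Cl (mesyl group in 18 only)
Why: Mesylation and E1cB elimination of a β-hydroxy ketone. Loss of the β-mesylate from the transient C8 enolate is faster than attack on C11. The Z isomer avoids allylic strain between the ester and the equatorial CH2Br group.

Step 13
Reactants: 19 (Z)-ene-keto-ester; 20 tetronic acid
Product: 22 spiro furan-2,4-dione, via Michael adduct 21 (not isolated)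
Conditions: 20 (1.2 equiv), MgBr2·OEt2 (1.2 equiv), i-Pr2NEt (2.2 equiv), CH2Cl2–MeCN, 0 °C, then 45 °C
Reagents that add atoms: none
Why: This is a domino Michael addition/intramolecular C-alkylation (Michael-initiated ring closure, a formal [4+1] annulation), a reaction type well known for cyclic 1,3-dicarbonyl C–H acids and halogen-bearing acceptors. The magnesium tetronate adds through C13 to C14, the only open β-carbon of 19 (C5 lies between two quaternary carbons, C8 is fully substituted), and the C8 enolate is protonated at once by the ammonium salt or by the acidic adduct to give 21. Compound 21 is still a vinylogous acid, and its anion displaces bromide at C11 through C13 in a 5-exo-tet closure of ring C, whereas O-alkylation would need a seven-membered ring and is disfavoured by the soft leaving group. C8 is set by thermodynamic protonation α to the C7 ketone (C14 equatorial, H8 β, because the axial epimer would be syn-axial to the C10 methyl group), so ring C closes between two equatorial arms and the B/C fusion is trans. C14 remains epimerisable (α to the ester, reversible Michael step) and should settle with the ester β, trans to the C7–C8 bond. C13 is the one kinetically fixed centre: in the alkylation transition state C8 stands perpendicular to the tetronate plane, and a magnesium ion on the more basic oxygen at C15 can be chelated by the C17 ester carbonyl only if C15 lies on the β side, which places C15 cis to the ester and C12 α. The step needs Michael addition to outrun γ-deprotonation at C9 with loss of bromide, which the buffered medium (tetronate as the strongest base) should secure, and it needs the absence of a free C8 enolate so that no cyclopropane forms.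

Step 14
Reactants: 22 spiro furan-2,4-dione
Product: 23 16-bromo ketone
Conditions: NBS, NH4OAc (cat.), THF–Et2O, rt
Reagents that add atoms: N-bromosuccinimide O=C1CCC(=O)N1Br
Why: α-Bromination of a ketone through its enol. The C15 ketone can enolise only toward C16 because C13 is quaternary, and it is the most enolisable carbonyl group. The 14β ester covers the face of ring D that looks toward C14, so bromine should enter from the C11 side.

Step 15
Reactants: 23 16-bromo ketone
Product: 25 epoxy lactone 7β-alcohol, via trans-bromohydrin 24 (not isolated)
Conditions: NaBH4, CeCl3·7H2O, MeOH–THF, −78 to −20 °C; then solid NaHCO3, 0 °C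
Reagents that add atoms: none
Why: Luche reduction followed by halohydrin-to-epoxide closure (intramolecular Williamson reaction), the way 1,2-anhydro sugars form from 2-hydroxy glycosyl halides. Hydride reaches C15 only from the C11 side, so O15 ends up on the C14 side, trans to bromine, and displaces it at C16, which fixes C15 and C16 as in the target. Axial 1,2-attack on the C7 enone gives the equatorial 7β-alcohol.

Step 16
Reactants: 25 epoxy lactone 7β-alcohol
Product: 26 5,6-didehydro-5-deoxyspirocaesalmin
Conditions: Ac2O, pyridine, CH2Cl2, 0 °C to rt
Reagents that add atoms: acetic anhydride CC(=O)OC(C)=O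
Why: Acetylation of the unhindered equatorial allylic alcohol; no nucleophilic catalyst is used, so as to spare the acyloxy-epoxide.

Step 17
Reactants: 26 5,6-didehydro-5-deoxyspirocaesalmin
Product: 28 spirocaesalmin, via 5α-hydroperoxide 27 (not isolated)
Conditions: Mn(dpm)3 (10 mol %), PhSiH3, O2 (1 atm), i-PrOH–CH2Cl2, 0 °C to rt; then PPh3, 0 °C
Reagents that add atoms: dioxygen O=O
Why: Mukaiyama hydration (metal hydride hydrogen atom transfer). Hydrogen goes to the accessible C6–H carbon and the tertiary C5 radical is trapped by oxygen. The β face is closed by the flanking C10 and 4β methyl groups, so oxygen enters from the α face and the trans-decalin with axial 5α-OH results. C5=C6 is the only alkene left.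

## Compound list

1 | 4,4-dimethylcyclohexane-1,3-dione | O=C1CCC(C)(C)C(=O)C1 | starting material
2 | 2,4,4-trimethylcyclohexane-1,3-dione | CC1C(=O)CCC(C)(C)C1=O | intermediate
3 | 3-isobutoxy-2,6,6-trimethylcyclohex-2-en-1-one | CC1=C(OCC(C)C)CCC(C)(C)C1=O | intermediate
4 | 3-isobutoxy-2,6,6-trimethyl-1-vinylcyclohex-2-en-1-ol (racemic tertiary carbinol, not isolated) | CC1=C(OCC(C)C)CCC(C)(C)C1(O)C=C | intermediate
5 | 2,4,4-trimethyl-3-vinylcyclohex-2-en-1-one | CC1=C(C=C)C(C)(C)CCC1=O | intermediate
6 | (S)-2,4,4-trimethyl-3-vinylcyclohex-2-en-1-ol (ring A dienol, 1α-OH) | CC1=C(C=C)C(C)(C)CC[C@@H]1O | intermediate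
7 | propiolic acid | C#CC(=O)O | starting material
8 | (S)-2,4,4-trimethyl-3-vinylcyclohex-2-en-1-yl propiolate | CC1=C(C=C)C(C)(C)CC[C@@H]1OC(=O)C#C | intermediate
9 | tricyclic dienyl lactone: rings A and B with C5=C6 and C8=C9, 10β-methyl, γ-lactone 1α-O–C11(=O)–C9 | O=C1O[C@H]2CCC(C)(C)C3=CCC=C1[C@@]23C | intermediate
10 | diene diol: 1α-OH, CH2OH (C11) on C9, C5=C6 and C8=C9, 10β-methyl | OCC1=CCC=C2C(C)(C)CC[C@H](O)[C@]12C | intermediate
11 | ene diol: 1α-OH, 9α-H, equatorial 9-CH2OH, C5=C6 | OC[C@H]1CCC=C2C(C)(C)CC[C@H](O)[C@]12C | intermediate
12 | bromo alcohol: 1α-OH, 9α-H, 9-CH2Br, C5=C6 (not isolated) | BrC[C@H]1CCC=C2C(C)(C)CC[C@H](O)[C@]12C | intermediate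
13 | bromo acetate: 1α-OAc, 9α-H, 9-CH2Br, C5=C6 | BrC[C@H]1CCC=C2C(C)(C)CC[C@H](OC(C)=O)[C@]12C | intermediate
14 | bromo enone: as 13 with C7=O conjugated to C5=C6 | BrC[C@H]1CC(=O)C=C2C(C)(C)CC[C@H](OC(C)=O)[C@]12C | intermediate
15 | methyl glyoxylate | COC(=O)C=O | starting material
16 | 7-trimethylsilyloxy-5,7-diene (silyl dienol ether of 14, not isolated) | BrC[C@H]1C=C(O[Si](C)(C)C)C=C2C(C)(C)CC[C@H](OC(C)=O)[C@]12C | intermediate
17 | aldol adduct: C8–CH(OH)CO2CH3, drawn with the side chain equatorial (H8 β), C14 epimers | BrC[C@H]1[C@H](C(O)C(=O)OC)C(=O)C=C2C(C)(C)CC[C@H](OC(C)=O)[C@]12C | intermediate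
18 | aldol mesylate (not isolated) | BrC[C@H]1[C@H](C(OS(C)(=O)=O)C(=O)OC)C(=O)C=C2C(C)(C)CC[C@H](OC(C)=O)[C@]12C | intermediate
19 | (Z)-ene-keto-ester: C8=C14H–CO2CH3 with the ester syn to C7=O, 9-CH2Br, 1α-OAc, C5=C6 | BrC[C@H]1/C(=C/C(=O)OC)C(=O)C=C2C(C)(C)CC[C@H](OC(C)=O)[C@]12C | intermediate
20 | tetronic acid (4-hydroxyfuran-2(5H)-one) | OC1=CC(=O)OC1 | starting material
21 | Michael adduct: 3-substituted tetronic acid bound through C13 to C14, H8 β, 14-CO2CH3 as in the target (not isolated) | BrC[C@H]1[C@H]([C@H](C(=O)OC)C3=C(O)COC3=O)C(=O)C=C2C(C)(C)CC[C@H](OC(C)=O)[C@]12C | intermediate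
22 | spiro furan-2,4-dione: rings A to D complete, C15 ketone β, C12 lactone carbonyl α, 14β-CO2CH3, 7-oxo-5-ene, 1α-OAc | COC(=O)[C@H]1[C@@H]2C(=O)C=C3C(C)(C)CC[C@H](OC(C)=O)[C@]3(C)[C@H]2C[C@]12C(=O)OCC2=O | intermediate
23 | 16-bromo ketone: as 22 with bromine at C16 on the face toward C11 | COC(=O)[C@H]1[C@@H]2C(=O)C=C3C(C)(C)CC[C@H](OC(C)=O)[C@]3(C)[C@H]2C[C@]12C(=O)O[C@@H](Br)C2=O | intermediate
24 | trans-bromohydrin: 7β-OH, 15-OH on the face toward C14, 16-Br on the face toward C11 (not isolated) | COC(=O)[C@H]1[C@@H]2[C@@H](O)C=C3C(C)(C)CC[C@H](OC(C)=O)[C@]3(C)[C@H]2C[C@]12C(=O)O[C@@H](Br)[C@@H]2O | intermediate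
25 | epoxy lactone 7β-alcohol: 15,16-epoxide as in the target, 1α-OAc, C5=C6 | COC(=O)[C@H]1[C@@H]2[C@@H](O)C=C3C(C)(C)CC[C@H](OC(C)=O)[C@]3(C)[C@H]2C[C@]12C(=O)O[C@@H]1O[C@@H]12 | intermediate
26 | 5,6-didehydro-5-deoxyspirocaesalmin (1α,7β-diacetate, C5=C6) | COC(=O)[C@H]1[C@@H]2[C@@H](OC(C)=O)C=C3C(C)(C)CC[C@H](OC(C)=O)[C@]3(C)[C@H]2C[C@]12C(=O)O[C@@H]1O[C@@H]12 | intermediate
27 | 5α-hydroperoxide of the target skeleton (not isolated) | COC(=O)[C@H]1[C@@H]2[C@@H](OC(C)=O)C[C@@]3(OO)C(C)(C)CC[C@H](OC(C)=O)[C@]3(C)[C@H]2C[C@]12C(=O)O[C@@H]1O[C@@H]12 | intermediate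
28 | spirocaesalmin | COC(=O)[C@H]1[C@@H]2[C@@H](OC(C)=O)C[C@@]3(O)C(C)(C)CC[C@H](OC(C)=O)[C@]3(C)[C@H]2C[C@]12C(=O)O[C@@H]1O[C@@H]12 | target

## Step count and least certain steps

- Total step count: 17.
- Longest linear sequence: 17 steps from 1. Compounds 7, 15 and 20 are bought and enter directly.

**Step 13 (key step).** The most likely failure is poor facial selectivity at C13. The two arms of the tetronate (C12 and C15) are similar in size, and the magnesium chelate to the C17 ester is the only element that tells them apart. A second danger is γ-deprotonation at C9 with loss of bromide before the Michael addition. A third is O-alkylation.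

The fallback separates the two bond formations and replaces the tetronate by a nucleophile with two very different arms:
1. It sets out from 21, made with catalytic Et3N at 0 °C and isolated. Tf2O and i-Pr2NEt would give the tetronate triflate F1.
2. Reduction with Pd(OAc)2, PPh3, HCO2H and Et3N would give the butenolide enone F2.
3. Luche reduction would give the butenolide 7β-alcohol F3.
4. Acetylation would give the butenolide diacetate F4.
5. Cs2CO3 in MeCN would form the 2-oxidofuran, which alkylates at C13 (5-exo-tet) with the small C15–H arm on the crowded β side. This gives the spiro enol lactone F5.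
6. NBS in aqueous THF attacks from the open C11 side and would give the 15-bromo-16-hydroxy lactone F6.
7. Ag2O closes the epoxide from the C14 side, so the fallback returns to the route at 26.

**Step 8.** What may go wrong is loss of facial or site selectivity. The freely rotating primary allylic hydroxyl group can also bind the catalyst and deliver hydrogen to the β face. The 1,4-diene may isomerise, or C5=C6 may be reduced as well.

The fallback replaces kinetic delivery by thermodynamic control at C9:
1. It sets out from 10. MnO2 would oxidise only the primary allylic alcohol, to the dienal F7.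
2. Acetylation of the 1α-OH, which also prevents lactol formation, would give the dienal acetate F8.
3. Conjugate hydrosilylation (Et3SiH, RhCl(PPh3)3), hydrolysis and equilibration with DBU would give the equatorial aldehyde F9.
4. NaBH4 would give the primary alcohol acetate F10.
5. An Appel bromination leads back to the route at 13.

**Step 15.** The likely failures are hydride attack anti to the neighbouring bromine in spite of the ester shield, reductive loss of bromine, or solvolysis of the acylal-type bromide by methanol. In each case the trans-bromohydrin does not form and the closure fails.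

The fallback builds the epoxide from an alkene by bromohydrin formation. The face is then set by the first, sterically controlled attack:
1. It sets out from 22. Tf2O and 2,6-di-tert-butyl-4-methylpyridine would give the enol triflate F11.
2. Pd(OAc)2, PPh3, HCO2H and Et3N would give the enol lactone enone F12.
3. NBS in aqueous THF would give the bromohydrin enone F13.
4. Ag2O would give the epoxy enone F14.
5. A Luche reduction of the C7 ketone returns to the route at 25.

**Step 17.** Three processes may go wrong:
- Hydrogen atom transfer to an alkene that lies between two quaternary carbons may be too slow.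
- During a long reaction the acyloxy-epoxide may be opened by the alcohol solvent.
- Trapping on the α face is hindered by the syn-axial 1α-acetate.

The fallback uses that same acetate as an internal nucleophile. It sets out from 26. NIS in wet MeCN would add iodine to C6 from the β face, while the 1α-acetate carbonyl oxygen attacks C5 from the α face (anti, diaxial addition by neighbouring group participation). Hydrolysis of the bridged acetoxonium ion, with the acetyl group staying on the secondary oxygen, would give the 6β-iodo-5α-alcohol F15. Radical deiodination with (Me3Si)3SiH and Et3B/air returns to the route at 28.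

## Further compounds

F1 | step 13 | tetronate triflate of the Michael adduct | BrC[C@H]1[C@H]([C@H](C(=O)OC)C3=C(OS(=O)(=O)C(F)(F)F)COC3=O)C(=O)C=C2C(C)(C)CC[C@H](OC(C)=O)[C@]12C
F2 | step 13 | butenolide enone (3-substituted furan-2(5H)-one on C14) | BrC[C@H]1[C@H]([C@H](C(=O)OC)C3=CCOC3=O)C(=O)C=C2C(C)(C)CC[C@H](OC(C)=O)[C@]12C
F3 | step 13 | butenolide 7β-alcohol | BrC[C@H]1[C@H]([C@H](C(=O)OC)C3=CCOC3=O)[C@@H](O)C=C2C(C)(C)CC[C@H](OC(C)=O)[C@]12C
F4 | step 13 | butenolide diacetate (1α,7β-diacetate) | BrC[C@H]1[C@H]([C@H](C(=O)OC)C3=CCOC3=O)[C@@H](OC(C)=O)C=C2C(C)(C)CC[C@H](OC(C)=O)[C@]12C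
F5 | step 13 | spiro enol lactone (furan-2(3H)-one, C15=C16, C15 β) | COC(=O)[C@H]1[C@@H]2[C@@H](OC(C)=O)C=C3C(C)(C)CC[C@H](OC(C)=O)[C@]3(C)[C@H]2C[C@]12C(=O)OC=C2
F6 | step 13 | 15-bromo-16-hydroxy lactone (Br toward C11, OH toward C14) | COC(=O)[C@H]1[C@@H]2[C@@H](OC(C)=O)C=C3C(C)(C)CC[C@H](OC(C)=O)[C@]3(C)[C@H]2C[C@]12C(=O)O[C@H](O)[C@H]2Br
F7 | step 8 | dienal (C11 aldehyde on C9=C8, 1α-OH) | O=CC1=CCC=C2C(C)(C)CC[C@H](O)[C@]12C
F8 | step 8 | dienal acetate (1α-OAc) | O=CC1=CCC=C2C(C)(C)CC[C@H](OC(C)=O)[C@]12C
F9 | step 8 | equatorial aldehyde (9α-H, 1α-OAc, C5=C6) | O=C[C@H]1CCC=C2C(C)(C)CC[C@H](OC(C)=O)[C@]12C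
F10 | step 8 | primary alcohol acetate (9α-H, 9-CH2OH, 1α-OAc) | OC[C@H]1CCC=C2C(C)(C)CC[C@H](OC(C)=O)[C@]12C
F11 | step 15 | enol triflate of the C15 ketone | COC(=O)[C@H]1[C@@H]2C(=O)C=C3C(C)(C)CC[C@H](OC(C)=O)[C@]3(C)[C@H]2C[C@]12C(=O)OC=C2OS(=O)(=O)C(F)(F)F
F12 | step 15 | enol lactone enone | COC(=O)[C@H]1[C@@H]2C(=O)C=C3C(C)(C)CC[C@H](OC(C)=O)[C@]3(C)[C@H]2C[C@]12C(=O)OC=C2
F13 | step 15 | bromohydrin enone (15-Br toward C11, 16-OH toward C14) | COC(=O)[C@H]1[C@@H]2C(=O)C=C3C(C)(C)CC[C@H](OC(C)=O)[C@]3(C)[C@H]2C[C@]12C(=O)O[C@H](O)[C@H]2Br
F14 | step 15 | epoxy enone | COC(=O)[C@H]1[C@@H]2C(=O)C=C3C(C)(C)CC[C@H](OC(C)=O)[C@]3(C)[C@H]2C[C@]12C(=O)O[C@@H]1O[C@@H]12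
F15 | step 17 | 6β-iodo-5α-alcohol | COC(=O)[C@H]1[C@@H]2[C@@H](OC(C)=O)[C@@H](I)[C@@]3(O)C(C)(C)CC[C@H](OC(C)=O)[C@]3(C)[C@H]2C[C@]12C(=O)O[C@@H]1O[C@@H]12
A1 | alternative 1 | allyl diester (C13 with allyl β and CO2CH3 α) | COC(=O)[C@H]1[C@@H]2[C@@H](OC(C)=O)C[C@@]3(O)C(C)(C)CC[C@H](OC(C)=O)[C@]3(C)[C@H]2C[C@]1(CC=C)C(=O)OC
A2 | alternative 2 | cassane furan (methyl 1α,7β-diacetoxy-5α-hydroxyvouacapan-17β-oate) | COC(=O)[C@H]1[C@@H]2[C@@H](OC(C)=O)C[C@@]3(O)C(C)(C)CC[C@H](OC(C)=O)[C@]3(C)[C@H]2Cc2occc21
A3 | alternative 3 | ester butenolide (C8–CH2CO2CH3, C9–CH2–butenolide) | COC(=O)C[C@@H]1[C@@H](OC(C)=O)C[C@@]2(O)C(C)(C)CC[C@H](OC(C)=O)[C@]2(C)[C@H]1CC1=CCOC1=O
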